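Ring A is lettered a to f: carbon a bears OMe, carbon b is the lone CH, carbons c, d and e bear bromine and carbon f bears the aryloxy oxygen. It is cut at bonds a–b and e–f. The contiguous H, Br, Br, Br run b–e is the carbon chain of 2,3,4-tribromothiophene, whose 1,1-dioxide serves as the diene. Carbons a and f come from [(2,4-dibromophenoxy)ethynyl]trimethylsilane, whose oxygen already carries ring B and whose silyl group holds the place of the methoxy oxygen. One inverse-demand Diels-Alder reaction with loss of SO2 closes ring A with every substituent placed; silicon is then exchanged for OH and the phenol is methylated.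

Key step: step 6

Remark: the target has no stereocentre; compounds 4, 9 and 13 form as racemates and their SMILES carry no stereodescriptor.

Step 1
Reactants: 1 tetrabromothiophene
Product: 3 2,3,4-tribromothiophene, via 3,4,5-tribromo-2-thienyllithium 2 (not isolated)
Conditions: n-BuLi (1.0 equiv), THF, −78 °C; then H2O, −78 °C to rt
Reagents that add atoms: none
Why: Bromine–lithium exchange is fastest at an alpha position of the thiophene and stops after one exchange at −78 °C, and protonolysis of the thienyllithium leaves a single alpha hydrogen (halogen–metal exchange then protonation).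

Step 2
Reactants: 3 2,3,4-tribromothiophene
Product: 5 2,3,4-tribromothiophene 1,1-dioxide, via 2,3,4-tribromothiophene 1-oxide 4 (not isolated)
Conditions: CF3CO3H [from urea·H2O2 and (CF3CO)2O], CH2Cl2/MeCN, 0 °C to rt
Reagents that add atoms: trifluoroperacetic acid, OOC(=O)C(F)(F)F, generated in the flask from urea-hydrogen peroxide, NC(N)=O.OO, and trifluoroacetic anhydride, O=C(OC(=O)C(F)(F)F)C(F)(F)F
Why: Trifluoroperacetic acid is electrophilic enough to oxidise the sulfur of an electron-poor halothiophene, and the non-aromatic 1-oxide 4 is oxidised faster than the thiophene, so the reaction should run through to the 1,1-dioxide, which the three halogens make isolable (peracid S-oxidation of a polyhalothiophene).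

Step 3
Reactants: 6 2,4-dibromophenol; 7 2,4,6-trivinylcyclotriboroxane–pyridine complex
Product: 8 2,4-dibromo-1-(ethenyloxy)benzene
Conditions: Cu(OAc)2 (1 equiv), pyridine, CH2Cl2, rt, air
Reagents that add atoms: none
Why: Chan-Lam O-vinylation, in which the vinyl group passes from boron to a divalent copper phenoxide and C–O reductive elimination follows at room temperature, leaves both aryl bromides untouched.

Step 4
Reactants: 8 2,4-dibromo-1-(ethenyloxy)benzene
Product: 11 2,4-dibromo-1-(ethynyloxy)benzene, via 2,4-dibromo-1-(1,2-dibromoethoxy)benzene 9 (not isolated), via 2,4-dibromo-1-{[(Z)-2-bromoethenyl]oxy}benzene 10 (not isolated)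
Conditions: Br2 (1.0 equiv), CH2Cl2, −78 °C; solvent removed; KOtBu (2.5 equiv), THF, −78 to 0 °C; cold aq. NH4Cl
Reagents that add atoms: none
Why: Bromine adds to the enol ether double bond far faster than it substitutes the deactivated ring B, and two successive base-induced dehydrobrominations by tert-butoxide (the second an anti elimination from the Z-bromovinyl ether) should give the terminal aryl ynol ether, which has no O-alkyl hydrogen through which it could fragment to a ketene.

Step 5
Reactants: 11 2,4-dibromo-1-(ethynyloxy)benzene
Product: 12 [(2,4-dibromophenoxy)ethynyl]trimethylsilane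
Conditions: Me3SiOTf, Et3N, Zn(OTf)2 (cat.), CH2Cl2, rt
Reagents that add atoms: trimethylsilyl trifluoromethanesulfonate, C[Si](C)(C)OS(=O)(=O)C(F)(F)F
Why: Zn(OTf)2 and Et3N turn the terminal alkyne into a zinc acetylide that is silylated at carbon by Me3SiOTf (zinc-catalysed C-silylation of a terminal alkyne), which needs no organolithium and therefore spares the aryl bromides, while the excess amine keeps the medium non-acidic; the smallest silyl group is chosen so that later ipso substitution stays easy.

Step 6
Reactants: 5 2,3,4-tribromothiophene 1,1-dioxide; 12 [(2,4-dibromophenoxy)ethynyl]trimethylsilane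
Product: 14 [3,4,5-tribromo-2-(2,4-dibromophenoxy)phenyl]trimethylsilane, via bridged sulfone cycloadduct 13 (not isolated)
Conditions: PhMe, 90 °C, 5 added slowly to 12 (1.5 equiv), under nitrogen
Reagents that add atoms: none
Why: Proposed new method: the dioxide 5, a non-aromatic cyclic diene whose LUMO is lowered by the sulfonyl group and three bromines, should undergo an asynchronous inverse-electron-demand [4+2] cycloaddition with the oxygen-raised HOMO of alkyne 12, and the bridged sulfone 13 should then lose SO2 by cheletropic extrusion because an arene is formed. The closest known reaction type is the Diels-Alder/SO2-extrusion benzannulation of tetrahalothiophene 1,1-dioxides with alkynes; a 1-aryloxy-2-silylalkyne has not been used as the two-carbon partner. Ring A closes by an intermolecular [4+2] annulation in which the four diene carbons become carbons b to e and the two alkyne carbons become carbons a and f, the new bonds being a–b and f–e. No stereocentre remains in 14 (the two bridgehead centres of racemic 13 vanish on aromatisation), so the selectivity needed is regiochemical: the silyl-bearing carbon, which is the nucleophilic beta carbon of the ynol ether and also the bulkier end, should bond first to the unhindered CH terminus of 5, placing developing negative charge on the diene carbon that carries sulfonyl and bromine and positive charge on the oxygen-bearing alkyne carbon beta to silicon, so that sterics and polarisation point the same way. Chemoselectivity against [4+2] self-dimerisation of 5 through its CH=CBr double bond is sought by adding 5 slowly to an excess of the more electron-rich 12.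

Step 7
Reactants: 14 [3,4,5-tribromo-2-(2,4-dibromophenoxy)phenyl]trimethylsilane
Product: 16 3,4,5-tribromo-2-(2,4-dibromophenoxy)phenol, via dibromo[3,4,5-tribromo-2-(2,4-dibromophenoxy)phenyl]borane 15 (not isolated)
Conditions: BBr3 (1.2 equiv), CH2Cl2, 0 °C to rt; volatiles removed; then H2O2, NaOH, THF/H2O, 0 °C; HCl work-up
Reagents that add atoms: hydrogen peroxide, OO
Why: Ipso-borodesilylation, in which BBr3 attacks the silicon-bearing carbon a (the cationic intermediate is stabilised by the C–Si bond and by the ortho aryloxy oxygen) and Me3SiBr leaves, is followed by alkaline peroxide oxidation of the C–B bond with aryl migration from boron to oxygen; a diaryl ether is inert to BBr3.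

Step 8
Reactants: 16 3,4,5-tribromo-2-(2,4-dibromophenoxy)phenol
Product: 17 1,2,3-tribromo-4-(2,4-dibromophenoxy)-5-methoxybenzene (the target)
Conditions: MeI, K2CO3, acetone, rt
Reagents that add atoms: iodomethane, CI
Why: Williamson ether synthesis, a bimolecular substitution of iodide by the acidic phenoxide at the methyl carbon, is placed last so that BBr3 never meets the methyl ether.

Compound list
1 | tetrabromothiophene | Brc1sc(Br)c(Br)c1Br | starting material
2 | 3,4,5-tribromo-2-thienyllithium (not isolated) | [Li]c1sc(Br)c(Br)c1Br | intermediate
3 | 2,3,4-tribromothiophene | Brc1csc(Br)c1Br | intermediate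
4 | 2,3,4-tribromothiophene 1-oxide (racemic at sulfur, not isolated) | O=S1C=C(Br)C(Br)=C1Br | intermediate
5 | 2,3,4-tribromothiophene 1,1-dioxide | O=S1(=O)C=C(Br)C(Br)=C1Br | intermediate
6 | 2,4-dibromophenol | Oc1ccc(Br)cc1Br | starting material
7 | 2,4,6-trivinylcyclotriboroxane–pyridine complex | C=CB1OB(C=C)OB(C=C)O1.c1ccncc1 | starting material
8 | 2,4-dibromo-1-(ethenyloxy)benzene | C=COc1ccc(Br)cc1Br | intermediate
9 | 2,4-dibromo-1-(1,2-dibromoethoxy)benzene (racemic, not isolated) | BrCC(Br)Oc1ccc(Br)cc1Br | intermediate
10 | 2,4-dibromo-1-{[(Z)-2-bromoethenyl]oxy}benzene (not isolated) | Br/C=C\Oc1ccc(Br)cc1Br | intermediate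
11 | 2,4-dibromo-1-(ethynyloxy)benzene | C#COc1ccc(Br)cc1Br | intermediate
12 | [(2,4-dibromophenoxy)ethynyl]trimethylsilane | C[Si](C)(C)C#COc1ccc(Br)cc1Br | intermediate
13 | bridged sulfone cycloadduct, 1,5,6-tribromo-2-(2,4-dibromophenoxy)-3-(trimethylsilyl)-7-thiabicyclo[2.2.1]hepta-2,5-diene 7,7-dioxide (racemic, not isolated) | C[Si](C)(C)C1=C(Oc2ccc(Br)cc2Br)C2(Br)C(Br)=C(Br)C1S2(=O)=O | intermediate
14 | [3,4,5-tribromo-2-(2,4-dibromophenoxy)phenyl]trimethylsilane | C[Si](C)(C)c1cc(Br)c(Br)c(Br)c1Oc1ccc(Br)cc1Br | intermediate
15 | dibromo[3,4,5-tribromo-2-(2,4-dibromophenoxy)phenyl]borane (not isolated) | BrB(Br)c1cc(Br)c(Br)c(Br)c1Oc1ccc(Br)cc1Br | intermediate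
16 | 3,4,5-tribromo-2-(2,4-dibromophenoxy)phenol | Oc1cc(Br)c(Br)c(Br)c1Oc1ccc(Br)cc1Br | intermediate
17 | 1,2,3-tribromo-4-(2,4-dibromophenoxy)-5-methoxybenzene | COc1cc(Br)c(Br)c(Br)c1Oc1ccc(Br)cc1Br | target

Total step count: 8. Longest linear sequence: 6 steps (steps 3 to 8, from 2,4-dibromophenol 6); the thiophene branch (steps 1 and 2) joins at step 6.

Steps most likely to fail

Step 6. The cycloaddition may be outrun by self-dimerisation of the dioxide, or the first bond may form in a stepwise [2+2] or ring-expansion mode or in the reversed orientation. The fallback gives up the cycloaddition and builds ring A by classical arene chemistry; it sets out from 2,4-dibromophenol (6) and comes back at the target 17. Chan-Lam O-arylation of 6 with commercial (2-methoxy-5-nitrophenyl)boronic acid (COc1ccc(cc1B(O)O)[N+](=O)[O-]; Cu(OAc)2, pyridine, 4 Å sieves, CH2Cl2, air, rt) should give 2,4-dibromo-1-(2-methoxy-5-nitrophenoxy)benzene F1. Reduction with Fe and NH4Cl in aqueous EtOH, which spares aryl bromides, gives 3-(2,4-dibromophenoxy)-4-methoxyaniline F2. The amino group on carbon d, whose para position (carbon a) is blocked by OMe, then directs two equivalents of NBS (MeCN, 0 °C) to its ortho positions, carbons c and e, giving 2,6-dibromo-3-(2,4-dibromophenoxy)-4-methoxyaniline F3. Sandmeyer bromination (t-BuONO, CuBr2, MeCN) replaces the nitrogen on carbon d by the third bromine and delivers 17.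

Step 7. Ipso substitution at the silicon-bearing carbon may be too slow on the tribrominated ring, so that protodesilylation by adventitious HBr takes over. The fallback sets out from 14 and comes back at 16. Iododesilylation with the smaller, stronger electrophile ICl (CH2Cl2, 0 °C) should give 1,2,3-tribromo-4-(2,4-dibromophenoxy)-5-iodobenzene F4. Iodine–magnesium exchange with iPrMgCl·LiCl (THF, −78 °C), much faster for the iodide than for any bromide, gives [3,4,5-tribromo-2-(2,4-dibromophenoxy)phenyl]magnesium chloride F5. Trapping with B(OMe)3 gives dimethyl [3,4,5-tribromo-2-(2,4-dibromophenoxy)phenyl]boronate F6, and oxidation with H2O2 and NaOH gives the phenol 16.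

Step 4. The alpha-bromo ether may be substituted by alkoxide instead of eliminating, the second elimination may stall, and the free terminal ynol ether may be consumed by addition of tert-butanol or by polymerisation. The fallback sets out from 8 and comes back at 12, so that the free alkyne 11 is never handled and step 5 is skipped. After bromination of 8 as before, Et3N (1.1 equiv, CH2Cl2, 0 °C) is used for the first dehydrobromination only, and the bromovinyl ether 10 is isolated. KN(SiMe3)2 (2.1 equiv, THF, −78 °C) then eliminates HBr and deprotonates the alkyne to potassium (2,4-dibromophenoxy)ethynide F7, which is quenched in the same flask with Me3SiCl to give 12.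

Further compounds
F1 | step 6 | 2,4-dibromo-1-(2-methoxy-5-nitrophenoxy)benzene | COc1ccc(cc1Oc1ccc(Br)cc1Br)[N+](=O)[O-]
F2 | step 6 | 3-(2,4-dibromophenoxy)-4-methoxyaniline | COc1ccc(N)cc1Oc1ccc(Br)cc1Br
F3 | step 6 | 2,6-dibromo-3-(2,4-dibromophenoxy)-4-methoxyaniline | COc1cc(Br)c(N)c(Br)c1Oc1ccc(Br)cc1Br
F4 | step 7 | 1,2,3-tribromo-4-(2,4-dibromophenoxy)-5-iodobenzene | Ic1cc(Br)c(Br)c(Br)c1Oc1ccc(Br)cc1Br
F5 | step 7 | [3,4,5-tribromo-2-(2,4-dibromophenoxy)phenyl]magnesium chloride | Cl[Mg]c1cc(Br)c(Br)c(Br)c1Oc1ccc(Br)cc1Br
F6 | step 7 | dimethyl [3,4,5-tribromo-2-(2,4-dibromophenoxy)phenyl]boronate | COB(OC)c1cc(Br)c(Br)c(Br)c1Oc1ccc(Br)cc1Br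
F7 | step 4 | potassium (2,4-dibromophenoxy)ethynide | [K+].[C-]#COc1ccc(Br)cc1Br
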